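## The problem

The target is a monocyclic bisabolane: a cyclohexane ring (C1–C6, methyl C15 on C3) joined at C6 to an eight-carbon chain (C7 with its exocyclic methylene C14, C8, C9, C10, C11 with methyls C12 and C13). The skeleton is simple; the task is seven stereocentres among four labile oxygen functions. Five stereocentres are on the ring: C1 (free OH), C2 (angelate), C3 and C4 (epoxide) and C6. C1–O is trans to C2–O and to the C6–C7 bond and cis to the epoxide oxygen, so C1 can serve as the reference for C2 (inversion), C6 (equilibration) and C3/C4 (hydroxyl delivery). C8 is insulated from the ring by sp2 carbon C7 and C10 lies two atoms further out, so both need reagent control. The two trisubstituted epoxides do not survive acid, the two (Z)-2-methylbut-2-enoates isomerise to tiglates under nucleophilic acyl-transfer catalysis and can migrate to the free C1–OH in base, and C8–O is allylic. The epoxides must therefore come last, the esters late, and every acidic step before them. The enabling feature is that the vicinal oxygenated carbons C1 and C2 lie between C3 (methyl) and C6 (chain), which are para to each other: with C3=C4 and C5=C6 as double bonds, ring C1–C6 is the 2,3-cis-dihydrodiol of a para-disubstituted toluene. A dioxygenase delivers such diols cis, whereas the target is trans, so one carbinol has to be inverted afterwards.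

## Retrosynthesis

**C10–O and C11–O (21 to 20).** The side-chain epoxide is removed first. It is the most acid-sensitive group and is remote from every other stereocentre, so it is best made last by a reagent that carries its own chirality. Diene 20 has one stereocentre fewer. The forward step must pick C10=C11 among four C=C bonds and one of its faces, which suits an electrophilic chiral dioxirane.

**C3–O and C4–O (20 to 19).** The ring epoxide oxygen is cis to C1–OH, which can deliver a metal-bound peroxide to C3=C4. Epoxidation while C1 and C2 are still an acetonide would occur on the opposite face, and epoxidation before the C2 ester is in place would remove the allylic activation the next cut relies on. The forward step must transfer oxygen from the C1 side to the ring alkene only.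

**C2–O with inversion (19 to 18 and 15).** The C2 ester bond is cut so that it forms in an SN2 step on cis-diol 18. One operation installs the angelate and converts the cis relationship left by a dioxygenase into the trans one of the target. Acylating a trans-diol would need a separate inversion and a choice between two similar hydroxyls; in 18 the choice is built in, because C2–OH is allylic and C1–OH is not. The forward step must spare the Z double bond of 15.

**Acetonide and C8–O acyl bond (18 to 17, then to 14 and 15 through 16).** The diol stays masked until all carbon–carbon bonds are made. The C8 ester is cut at the acyl–oxygen bond (retention) and is placed before the hydrolysis, so that C8–OH never competes in the Mitsunobu step. The forward acylation must not isomerise the angelate, and the hydrolysis is the last acidic step.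

**C8 stereocentre and C7–C8 (14 to 13 to 12, then to 9 and 11; 11 from 10).** Cutting C7–C8 gives alkenyl triflate 9 and the five-carbon aldehyde 11, made from commercial 10. The neighbouring cut C6–C7 with the whole chain would need an sp3–sp2 coupling at a ring carbon next to C1–O. Since C6 cannot control C8 through C7, C8 is set separately by oxidation to enone 13 and catalyst-controlled reduction.

**C7–O and C6–H (9 to 8, then to 6 through 7).** Triflate 9 is the kinetic enol derivative of methyl ketone 8, and 8 comes from conjugate reduction of dienone 6. A ketone at C7 is what activates C5=C6 alone for reduction and leaves C3=C4 for the epoxide. The price is C6: protonation is expected to give the cis epimer 7, which must be equilibrated to trans 8.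

**C6–C7 (6 to 3 and 4 through 5).** The acetyl group is cut at the sp2–sp2 bond into vinyl iodide 3 and the acyl-anion equivalent 4. The iodine that steers the enzyme is reused as the coupling handle. The forward Stille coupling must be mild enough for a diene that dimerises on standing.

**C1–O and C2–O (3 to 2 to 1).** Removing the acetonide and both oxygens returns the ring to arene 1. No small reagent adds two cis oxygens enantioselectively to one bond of a benzene ring; the dioxygenase does, and all ring carbons, the methyl group, the handle and C1 come from one commodity compound. The enzyme must place iodine, not methyl, in its larger pocket.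

## Roads not taken

**Alternative 1:** The cut is C3=C4, opening A1 (the target without its ring epoxide) to acyclic triene A2 with a vinyl group on C5 and an isopropenyl group on C2. The forward step is ring-closing metathesis with the second-generation Grubbs catalyst RuCl2(=CHPh)(H2IMes)(PCy3) and loss of ethylene.
- Merits: the closure is neutral, tolerates esters and the side-chain epoxide, and six-membered trisubstituted cycloalkenes are among the most reliable metathesis products. There is no enolisable ketone beside C1–O, and C6 is set by acyclic C–C bond formation, not by epimerisation. In this respect it is better than the chosen plan.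
- Weak points: A2 already carries C1, C2, C6, C8 and C10, so five stereocentres must be built by acyclic methods and carried with two angelates. A1 still faces the same ring epoxidation.
- Comparison: the chosen plan sets against this the ring, both ring oxygens and the absolute configuration in one step, so far fewer stereodefining steps.

**Alternative 2:** The cut is C4–C5. The forward step is a Ferrier carbocyclisation: Hg(OCOCF3)2 (divalent mercury) in aqueous acetone converts enopyranoside A4 into hydroxycyclohexanone A3.
- Merits: absolute configuration comes from glucose without an enzyme. The trans C1–O/C2–O relationship and the C3 tertiary carbinol come ready-made, so no inversion and no directed epoxidation are needed to fix C3. In these two respects it is better than the chosen plan.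
- Weak points: A4 needs a branched (2-C-methyl) sugar, two 4-methoxybenzyl ethers and a 6-deoxy-5-ene, which is many steps before the key step. In A3 the chain must still be attached at a ketone carbon beside a β-alkoxy group, which raises the same C6 and elimination issues. The C4 carbinol must be activated and displaced by the C3 oxygen, and a stoichiometric mercury salt is used.
- Comparison: the chosen plan sets against this its length, roughly half, and the absence of hydroxyl protecting-group manipulation.

**Alternative 3:** The cuts are C5–C6 and C1–C2. The forward step is a Diels–Alder reaction of isoprene A7 with imide A6 under a chiral bis(oxazoline) complex of Cu(SbF6)2 (divalent copper), giving A5.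
- Merits: one catalytic step builds the ring with the methyl group and C3=C4 in place. It sets C1 and C6 trans from the E dienophile, which is the relationship the chosen plan secures only by equilibration; here it is clearly better.
- Weak points: C2 is a CH2 group in A5. Its oxygen needs an allylic C–H oxidation next to C3 that competes with C5 and C15 and must give the right configuration. Isoprene is a sluggish diene with imperfect para selectivity, and the β-benzoyloxy imide can eliminate on enolisation.
- Comparison: the chosen plan sets against this both ring oxygens delivered in step 1 and no C–H oxidation.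

Key step: step 1

Assumption: iodine, the larger para substituent, takes the enzyme pocket that holds the single substituent of a monosubstituted arene, so that 2 has the (1S,2S) configuration drawn. The atom numbering is that of "The problem".

## Route

Step 1
Reactants: 1 4-iodotoluene
Product: 2 (1S,2S)-3-iodo-6-methylcyclohexa-3,5-diene-1,2-diol
Conditions: E. coli JM109 (pDTG601) whole cells expressing toluene dioxygenase (no diol dehydrogenase), glucose, air, phosphate buffer pH 7, 30 °C; EtOAc extraction, recrystallisation
Reagents that add atoms: dioxygen, O=O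
Why: Arene cis-dihydroxylation by a Rieske non-haem iron dioxygenase, the known reaction of toluene dioxygenase with para-substituted iodobenzenes. Electrons from NADH pass through reductase and ferredoxin to the Rieske [2Fe–2S] cluster and on to the mononuclear iron, which binds O2 and transfers both oxygen atoms to the same face of one arene C=C bond, so C1–O and C2–O form cis. No ring is closed: the carbocycle is the arene itself, which keeps the diene C3=C4/C5=C6. Both new stereocentres are set by the active site, which delivers oxygen from a fixed face to the bond next to the substituent held in its larger pocket. The selectivity needed is between the two symmetry-related ortho/meta bonds, which lead to opposite enantiomers; the larger size of iodine compared with methyl is what should direct the enzyme to the (1S,2S) diol, with C1 (next to C–I) already in the target configuration. The host lacks the dehydrogenase that would rearomatise the diol to a catechol; benzylic hydroxylation of the methyl group is the side reaction to watch.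

Step 2
Reactants: 2 (1S,2S)-3-iodo-6-methylcyclohexa-3,5-diene-1,2-diol
Product: 3 (3aS,7aS)-4-iodo-2,2,7-trimethyl-3a,7a-dihydro-1,3-benzodioxole
Conditions: 2,2-dimethoxypropane, p-TsOH (cat.), acetone, 0 °C to rt
Reagents that add atoms: 2,2-dimethoxypropane, COC(C)(C)OC
Why: Acid-catalysed transketalisation; the cis-diol closes a dioxolane without touching the stereocentres, and the acetonide stops acid-promoted dehydration of the dienediol to a phenol.

Step 3
Reactants: 3 (3aS,7aS)-4-iodo-2,2,7-trimethyl-3a,7a-dihydro-1,3-benzodioxole; 4 tributyl(1-ethoxyvinyl)stannane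
Product: 6 1-[(3aR,7aS)-2,2,7-trimethyl-3a,7a-dihydro-1,3-benzodioxol-4-yl]ethan-1-one, via 1-ethoxyvinyl diene acetonide 5 (not isolated)
Conditions: Pd(PPh3)4 (5 mol%), CuI (10 mol%), DMF, 45 °C; then 1 M HCl, THF, 0 °C
Reagents that add atoms: water, O
Why: Stille coupling followed by enol ether hydrolysis; zerovalent palladium inserts into C6–I, CuI speeds transmetallation so that the diene has little time to dimerise, and cold dilute acid cleaves the enol ether much faster than the acetonide.

Step 4
Reactants: 6 1-[(3aR,7aS)-2,2,7-trimethyl-3a,7a-dihydro-1,3-benzodioxol-4-yl]ethan-1-one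
Product: 8 1-[(3aR,4S,7aS)-2,2,7-trimethyl-3a,4,5,7a-tetrahydro-1,3-benzodioxol-4-yl]ethan-1-one, via cis-acetyl epimer 7 (not isolated)
Conditions: [(Ph3P)CuH]6 (0.3 equiv), PhMe, H2O (5 equiv), rt; filtration; then DBU (0.2 equiv), CH2Cl2, 0 °C to rt
Reagents that add atoms: none
Why: Conjugate reduction by a monovalent copper hydride, then base-mediated epimerisation; hydride adds to C5 (1,6-addition would require attack at the fully substituted C3), and protonation anti to the dioxolane should give mainly 7. DBU equilibrates C6 to 8, in which acetyl is equatorial while C2–O stays pseudoaxial and free of allylic strain with the C3 methyl, whereas 7 must either place acetyl 1,3-diaxial to C2–O or give up that arrangement.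

Step 5
Reactants: 8 1-[(3aR,4S,7aS)-2,2,7-trimethyl-3a,4,5,7a-tetrahydro-1,3-benzodioxol-4-yl]ethan-1-one
Product: 9 1-[(3aR,4S,7aS)-2,2,7-trimethyl-3a,4,5,7a-tetrahydro-1,3-benzodioxol-4-yl]ethenyl trifluoromethanesulfonate
Conditions: KN(SiMe3)2 (1.1 equiv), THF, −78 °C (ketone added to base); PhNTf2, −78 to 0 °C
Reagents that add atoms: N-phenylbis(trifluoromethanesulfonimide), O=S(=O)(N(c1ccccc1)S(=O)(=O)C(F)(F)F)C(F)(F)F
Why: Kinetic enolisation and O-triflation; the hindered amide removes a methyl proton, not the tertiary C6–H, so the terminal enol triflate forms and the C6 configuration is untouched.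

Step 6
Reactants: 10 4-methylpent-3-en-1-ol
Product: 11 4-methylpent-3-enal
Conditions: Dess–Martin periodinane, pyridine, CH2Cl2, 0 °C; used at once
Reagents that add atoms: none
Why: Dess–Martin oxidation of a primary alcohol under buffered non-aqueous conditions, which keeps the β,γ-unsaturated aldehyde from isomerising into conjugation.

Step 7
Reactants: 9 1-[(3aR,4S,7aS)-2,2,7-trimethyl-3a,4,5,7a-tetrahydro-1,3-benzodioxol-4-yl]ethenyl trifluoromethanesulfonate; 11 4-methylpent-3-enal
Product: 12 (3RS)-6-methyl-2-[(3aR,4R,7aS)-2,2,7-trimethyl-3a,4,5,7a-tetrahydro-1,3-benzodioxol-4-yl]hepta-1,5-dien-3-ol (both C8 epimers)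
Conditions: CrCl2 (4 equiv), NiCl2 (2 mol%), DMF, rt
Reagents that add atoms: none
Why: Nozaki–Hiyama–Kishi coupling; zerovalent nickel inserts into C7–OTf, the alkenyl group passes to trivalent chromium and adds to the aldehyde, forming C7–C8 without base that would enolise 11. No control at C8 is needed because both epimers are oxidised in step 8.

Step 8
Reactants: 12 (3RS)-6-methyl-2-[(3aR,4R,7aS)-2,2,7-trimethyl-3a,4,5,7a-tetrahydro-1,3-benzodioxol-4-yl]hepta-1,5-dien-3-ol
Product: 13 6-methyl-2-[(3aR,4R,7aS)-2,2,7-trimethyl-3a,4,5,7a-tetrahydro-1,3-benzodioxol-4-yl]hepta-1,5-dien-3-one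
Conditions: Dess–Martin periodinane, pyridine, CH2Cl2, 0 °C
Reagents that add atoms: none
Why: Dess–Martin oxidation of a secondary allylic alcohol; neutral conditions avoid migration of C10=C11 into conjugation with the new ketone.

Step 9
Reactants: 13 6-methyl-2-[(3aR,4R,7aS)-2,2,7-trimethyl-3a,4,5,7a-tetrahydro-1,3-benzodioxol-4-yl]hepta-1,5-dien-3-one
Product: 14 (3S)-6-methyl-2-[(3aR,4R,7aS)-2,2,7-trimethyl-3a,4,5,7a-tetrahydro-1,3-benzodioxol-4-yl]hepta-1,5-dien-3-ol
Conditions: (R)-Me-CBS oxazaborolidine (0.5 equiv), catecholborane (1.5 equiv), PhMe, −78 °C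
Reagents that add atoms: none
Why: Corey–Bakshi–Shibata reduction; the oxazaborolidine binds the ketone with the α-branched alkenyl carbon C7 as the large and the CH2 group C9 as the small substituent and delivers hydride to one face, giving the (8S) alcohol by reagent control. 1,2-Reduction outruns hydroboration at −78 °C.

Step 10
Reactants: 14 (3S)-6-methyl-2-[(3aR,4R,7aS)-2,2,7-trimethyl-3a,4,5,7a-tetrahydro-1,3-benzodioxol-4-yl]hepta-1,5-dien-3-ol; 15 angelic acid
Product: 17 (3S)-6-methyl-2-[(3aR,4R,7aS)-2,2,7-trimethyl-3a,4,5,7a-tetrahydro-1,3-benzodioxol-4-yl]hepta-1,5-dien-3-yl (2Z)-2-methylbut-2-enoate, via angelic 2,4,6-trichlorobenzoic anhydride 16 (not isolated)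
Conditions: 15, 2,4,6-trichlorobenzoyl chloride, Et3N, PhMe, rt; then 14, PhMe, 80 °C (no DMAP)
Reagents that add atoms: none
Why: Yamaguchi-type esterification through the mixed anhydride; the alcohol attacks the unhindered angeloyl carbonyl, and omitting a nucleophilic catalyst avoids the addition–elimination that turns angelates into tiglates. The C8–O bond is not broken, so configuration is retained.

Step 11
Reactants: 17 (3S)-6-methyl-2-[(3aR,4R,7aS)-2,2,7-trimethyl-3a,4,5,7a-tetrahydro-1,3-benzodioxol-4-yl]hepta-1,5-dien-3-yl (2Z)-2-methylbut-2-enoate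
Product: 18 (3S)-2-[(1R,5S,6R)-5,6-dihydroxy-4-methylcyclohex-3-en-1-yl]-6-methylhepta-1,5-dien-3-yl (2Z)-2-methylbut-2-enoate
Conditions: AcOH/H2O (4:1), 45 °C
Reagents that add atoms: none
Why: Acid hydrolysis of the isopropylidene acetal, placed as the last acidic step before either epoxide exists; the ester and the alkenes tolerate warm aqueous acetic acid.

Step 12
Reactants: 18 (3S)-2-[(1R,5S,6R)-5,6-dihydroxy-4-methylcyclohex-3-en-1-yl]-6-methylhepta-1,5-dien-3-yl (2Z)-2-methylbut-2-enoate; 15 angelic acid
Product: 19 (3S)-2-[(1R,5R,6R)-6-hydroxy-4-methyl-5-{[(2Z)-2-methylbut-2-enoyl]oxy}cyclohex-3-en-1-yl]-6-methylhepta-1,5-dien-3-yl (2Z)-2-methylbut-2-enoate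
Conditions: PPh3 (2 equiv), iPrO2CN=NCO2iPr (2 equiv), 15 (2 equiv), PhMe, 0 °C to rt
Reagents that add atoms: none
Why: Mitsunobu esterification with inversion; the allylic, pseudoaxial C2–OH is activated as its oxyphosphonium ion (directly or through the dioxaphosphorane of the cis-diol) and displaced by angelate in an SN2 step, making C2–O trans to C1–O. The non-allylic equatorial C1–OH is not displaced, and the acid is never activated at its carbonyl, so the Z geometry is kept.

Step 13
Reactants: 19 (3S)-2-[(1R,5R,6R)-6-hydroxy-4-methyl-5-{[(2Z)-2-methylbut-2-enoyl]oxy}cyclohex-3-en-1-yl]-6-methylhepta-1,5-dien-3-yl (2Z)-2-methylbut-2-enoate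
Product: 20 (1R,2S,3S,4S,6R,8S)-2,8-bis(angeloyloxy)-3,4-epoxybisabola-7(14),10-dien-1-ol (numbering of this proposal)
Conditions: VO(acac)2 (10 mol%), t-BuOOH (2 equiv, decane), CH2Cl2, 0 °C to rt
Reagents that add atoms: tert-butyl hydroperoxide, CC(C)(C)OO
Why: Vanadium-catalysed hydroxyl-directed epoxidation of a homoallylic cyclohexenol; the vanadium alkoxide of C1–OH carries the peroxide to the face of C3=C4 on its own side, so C3 and C4 are set with the oxygen cis to C1–OH and trans to the C2 ester. C10=C11 has no hydroxyl within reach and the angelate alkenes are electron-poor.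

Step 14
Reactants: 20 (1R,2S,3S,4S,6R,8S)-2,8-bis(angeloyloxy)-3,4-epoxybisabola-7(14),10-dien-1-ol
Product: 21 (1R,2S,3S,4S,6R,8S,10R)-2,8-bis(angeloyloxy)-3,4:10,11-diepoxybisabol-7(14)-en-1-ol (target)
Conditions: 1,2:4,5-di-O-isopropylidene-β-D-erythro-2,3-hexodiulo-2,6-pyranose (0.3 equiv), KHSO5 (as 2KHSO5·KHSO4·K2SO4), K2CO3, Bu4NHSO4 (cat.), Na2B4O7 buffer, MeCN/CH2(OMe)2/H2O, 0 °C
Reagents that add atoms: potassium peroxymonosulfate KHSO5, [K+].[O-]S(=O)(=O)OO
Why: Shi epoxidation; the dioxirane of the D-fructose-derived ketone transfers oxygen through a spiro transition state to one face of the electron-rich C10=C11 bond and should set C10 as R by reagent control. The ester-deactivated C7=C14 and the angelate alkenes are poor substrates for an electrophilic dioxirane.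

## Compound list

1 | 4-iodotoluene | Cc1ccc(I)cc1 | starting material
2 | (1S,2S)-3-iodo-6-methylcyclohexa-3,5-diene-1,2-diol | IC1=CC=C(C)[C@H](O)[C@@H]1O | intermediate
3 | (3aS,7aS)-4-iodo-2,2,7-trimethyl-3a,7a-dihydro-1,3-benzodioxole | IC1=CC=C(C)[C@@H]2OC(C)(C)O[C@H]12 | intermediate
4 | tributyl(1-ethoxyvinyl)stannane | CCCC[Sn](CCCC)(CCCC)C(=C)OCC | starting material
5 | (3aR,7aS)-4-(1-ethoxyethenyl)-2,2,7-trimethyl-3a,7a-dihydro-1,3-benzodioxole | C=C(OCC)C1=CC=C(C)[C@@H]2OC(C)(C)O[C@H]12 | intermediate (not isolated)
6 | 1-[(3aR,7aS)-2,2,7-trimethyl-3a,7a-dihydro-1,3-benzodioxol-4-yl]ethan-1-one | CC(=O)C1=CC=C(C)[C@@H]2OC(C)(C)O[C@H]12 | intermediate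
7 | 1-[(3aR,4R,7aS)-2,2,7-trimethyl-3a,4,5,7a-tetrahydro-1,3-benzodioxol-4-yl]ethan-1-one (acetyl cis to C1–O) | CC(=O)[C@@H]1CC=C(C)[C@@H]2OC(C)(C)O[C@H]12 | intermediate (not isolated)
8 | 1-[(3aR,4S,7aS)-2,2,7-trimethyl-3a,4,5,7a-tetrahydro-1,3-benzodioxol-4-yl]ethan-1-one (acetyl trans to C1–O) | CC(=O)[C@H]1CC=C(C)[C@@H]2OC(C)(C)O[C@H]12 | intermediate
9 | 1-[(3aR,4S,7aS)-2,2,7-trimethyl-3a,4,5,7a-tetrahydro-1,3-benzodioxol-4-yl]ethenyl trifluoromethanesulfonate | C=C(OS(=O)(=O)C(F)(F)F)[C@H]1CC=C(C)[C@@H]2OC(C)(C)O[C@H]12 | intermediate
10 | 4-methylpent-3-en-1-ol | CC(C)=CCCO | starting material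
11 | 4-methylpent-3-enal | CC(C)=CCC=O | intermediate
12 | (3RS)-6-methyl-2-[(3aR,4R,7aS)-2,2,7-trimethyl-3a,4,5,7a-tetrahydro-1,3-benzodioxol-4-yl]hepta-1,5-dien-3-ol (C8 epimers) | C=C(C(O)CC=C(C)C)[C@H]1CC=C(C)[C@@H]2OC(C)(C)O[C@H]12 | intermediate
13 | 6-methyl-2-[(3aR,4R,7aS)-2,2,7-trimethyl-3a,4,5,7a-tetrahydro-1,3-benzodioxol-4-yl]hepta-1,5-dien-3-one | C=C(C(=O)CC=C(C)C)[C@H]1CC=C(C)[C@@H]2OC(C)(C)O[C@H]12 | intermediate
14 | (3S)-6-methyl-2-[(3aR,4R,7aS)-2,2,7-trimethyl-3a,4,5,7a-tetrahydro-1,3-benzodioxol-4-yl]hepta-1,5-dien-3-ol | C=C([C@H](CC=C(C)C)O)[C@H]1CC=C(C)[C@@H]2OC(C)(C)O[C@H]12 | intermediate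
15 | angelic acid, (2Z)-2-methylbut-2-enoic acid | C/C=C(/C)C(=O)O | starting material
16 | (2Z)-2-methylbut-2-enoic 2,4,6-trichlorobenzoic anhydride | C/C=C(/C)C(=O)OC(=O)c1c(Cl)cc(Cl)cc1Cl | intermediate (not isolated)
17 | (3S)-6-methyl-2-[(3aR,4R,7aS)-2,2,7-trimethyl-3a,4,5,7a-tetrahydro-1,3-benzodioxol-4-yl]hepta-1,5-dien-3-yl (2Z)-2-methylbut-2-enoate | C=C([C@H](CC=C(C)C)OC(=O)/C(C)=C\C)[C@H]1CC=C(C)[C@@H]2OC(C)(C)O[C@H]12 | intermediate
18 | (3S)-2-[(1R,5S,6R)-5,6-dihydroxy-4-methylcyclohex-3-en-1-yl]-6-methylhepta-1,5-dien-3-yl (2Z)-2-methylbut-2-enoate | C=C([C@H](CC=C(C)C)OC(=O)/C(C)=C\C)[C@H]1CC=C(C)[C@H](O)[C@@H]1O | intermediate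
19 | (3S)-2-[(1R,5R,6R)-6-hydroxy-4-methyl-5-{[(2Z)-2-methylbut-2-enoyl]oxy}cyclohex-3-en-1-yl]-6-methylhepta-1,5-dien-3-yl (2Z)-2-methylbut-2-enoate | C=C([C@H](CC=C(C)C)OC(=O)/C(C)=C\C)[C@H]1CC=C(C)[C@@H](OC(=O)/C(C)=C\C)[C@@H]1O | intermediate
20 | (1R,2S,3S,4S,6R,8S)-2,8-bis(angeloyloxy)-3,4-epoxybisabola-7(14),10-dien-1-ol | C=C([C@H](CC=C(C)C)OC(=O)/C(C)=C\C)[C@H]1C[C@@H]2O[C@]2(C)[C@@H](OC(=O)/C(C)=C\C)[C@@H]1O | intermediate
21 | (1R,2S,3S,4S,6R,8S,10R)-2,8-bis(angeloyloxy)-3,4:10,11-diepoxybisabol-7(14)-en-1-ol | C=C([C@H](C[C@H]1OC1(C)C)OC(=O)/C(C)=C\C)[C@H]1C[C@@H]2O[C@]2(C)[C@@H](OC(=O)/C(C)=C\C)[C@@H]1O | target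

## Step count and least certain steps

Total: 14 steps. Longest linear sequence: 13 steps (1 to 21 through steps 1–5 and 7–14); step 6 is the only step off the main line.

**Step 1 (key step).** The most likely failure is incomplete discrimination between iodine and methyl in the binding pocket, which would erode the enantiomeric purity of 2; benzylic hydroxylation and substrate toxicity could also limit throughput. Fallback: the purity is secured chemically instead of by the enzyme alone. Material 2 of reduced purity is carried unchanged through steps 2 to 9. The oxazaborolidine of step 9 imposes the (8S) configuration on both ring enantiomers, so the antipodal ring series ends as the diastereomeric alcohol F1. F1 is removed by chromatography and the route continues from 14 as a single stereoisomer.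

**Step 4.** Two processes threaten it: β-elimination of the C1 oxygen from the C6 enolate, followed by loss of water and aromatisation, and an equilibrium that does not favour the trans epimer strongly enough. Fallback: the C6 stereocentre is made by carbon–carbon bond formation at a radical, not by protonation. Setting out from 3, Pd(OAc)2/PPh3, CO and MeOH/Et3N should give the methyl dienoate F2. [(Ph3P)CuH]6 reduces it to the saturated ester F3 (C6 configuration irrelevant), and LiOH gives the acid F4. N-Hydroxyphthalimide with N,N′-diisopropylcarbodiimide gives the redox-active ester F5. NiCl2·glyme/2,2′-bipyridine with (1-ethoxyvinyl)zinc chloride then captures the C6 radical on the face away from the cis-fused dioxolane to give the trans enol ether F6. Cold dilute HCl returns the route to 8.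

**Step 13.** Oxygen may be delivered to the wrong alkene: the same vanadium alkoxide can reach C7=C14, and the ring conformer with axial C1–OH needed for delivery to C3=C4 is the less populated one. Fallback: the allylic C2–OH that the enzyme installed is used as the director before it is inverted. Setting out from 18, VO(acac)2/t-BuOOH should give the epoxy cis-diol F7, with oxygen cis to both hydroxyls. The Mitsunobu reaction with 15 then displaces the axial C2–O bond and returns the route to 20.

**Step 12.** Regiocontrol may be lost (displacement at C1), SN2′ attack at C4 or elimination to a diene may compete, and the weakly acidic angelic acid may react slowly. Fallback: inversion by oxidation and reduction. Setting out from 18, MnO2 oxidises only the allylic C2–OH to the hydroxy enone F8. NaBH4/CeCl3 (Luche reduction, axial hydride attack) should give the trans-diol F9, whose allylic C2–OH is acylated with mixed anhydride 16 to return to 19.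

**Step 14.** In the basic medium the C2 angelate may migrate to the free C1–OH or hydrolyse, and the dioxirane may oxidise the C1 carbinol. Fallback: a protecting-group detour. Setting out from 20, Et3SiCl/imidazole gives the C1 triethylsilyl ether F10 and the same epoxidation gives its diepoxide F11. HF·pyridine buffered with pyridine at 0 °C removes the silyl group and returns the route to 21.

**Step 9.** The skipped α-methylene ketone 13 may isomerise into conjugation or oligomerise before it is reduced, and facial discrimination may be weaker than for simple enones. Fallback: C8 is set during carbon–carbon bond formation. Setting out from 9 and 11, a Nozaki–Hiyama–Kishi coupling with stoichiometric CrCl2 bound to a chiral oxazoline–sulfonamide ligand (Et3N, NiCl2 catalyst, THF) gives 14 directly; no new compound is formed.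

## Further compounds

F1 | step 1 | (3S)-6-methyl-2-[(3aS,4S,7aR)-2,2,7-trimethyl-3a,4,5,7a-tetrahydro-1,3-benzodioxol-4-yl]hepta-1,5-dien-3-ol | C=C([C@H](CC=C(C)C)O)[C@@H]1CC=C(C)[C@H]2OC(C)(C)O[C@@H]12
F2 | step 4 | methyl (3aR,7aS)-2,2,7-trimethyl-3a,7a-dihydro-1,3-benzodioxole-4-carboxylate | COC(=O)C1=CC=C(C)[C@@H]2OC(C)(C)O[C@H]12
F3 | step 4 | methyl (3aR,7aS)-2,2,7-trimethyl-3a,4,5,7a-tetrahydro-1,3-benzodioxole-4-carboxylate (C4 epimers) | COC(=O)C1CC=C(C)[C@@H]2OC(C)(C)O[C@H]12
F4 | step 4 | (3aR,7aS)-2,2,7-trimethyl-3a,4,5,7a-tetrahydro-1,3-benzodioxole-4-carboxylic acid (C4 epimers) | OC(=O)C1CC=C(C)[C@@H]2OC(C)(C)O[C@H]12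
F5 | step 4 | 1,3-dioxoisoindolin-2-yl (3aR,7aS)-2,2,7-trimethyl-3a,4,5,7a-tetrahydro-1,3-benzodioxole-4-carboxylate (C4 epimers) | O=C(ON1C(=O)c2ccccc2C1=O)C1CC=C(C)[C@@H]2OC(C)(C)O[C@H]12
F6 | step 4 | (3aR,4S,7aS)-4-(1-ethoxyethenyl)-2,2,7-trimethyl-3a,4,5,7a-tetrahydro-1,3-benzodioxole | C=C(OCC)[C@H]1CC=C(C)[C@@H]2OC(C)(C)O[C@H]12
F7 | step 13 | (1R,2R,3R,4S,6R,8S)-8-(angeloyloxy)-3,4-epoxybisabola-7(14),10-diene-1,2-diol (cis-diol, epoxide cis to both hydroxyls) | C=C([C@H](CC=C(C)C)OC(=O)/C(C)=C\C)[C@H]1C[C@@H]2O[C@]2(C)[C@H](O)[C@@H]1O
F8 | step 12 | (3S)-2-[(1R,6R)-6-hydroxy-4-methyl-5-oxocyclohex-3-en-1-yl]-6-methylhepta-1,5-dien-3-yl (2Z)-2-methylbut-2-enoate | C=C([C@H](CC=C(C)C)OC(=O)/C(C)=C\C)[C@H]1CC=C(C)C(=O)[C@@H]1O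
F9 | step 12 | (3S)-2-[(1R,5R,6R)-5,6-dihydroxy-4-methylcyclohex-3-en-1-yl]-6-methylhepta-1,5-dien-3-yl (2Z)-2-methylbut-2-enoate (trans-diol) | C=C([C@H](CC=C(C)C)OC(=O)/C(C)=C\C)[C@H]1CC=C(C)[C@@H](O)[C@@H]1O
F10 | step 14 | C1 triethylsilyl ether of 20 | C=C([C@H](CC=C(C)C)OC(=O)/C(C)=C\C)[C@H]1C[C@@H]2O[C@]2(C)[C@@H](OC(=O)/C(C)=C\C)[C@@H]1O[Si](CC)(CC)CC
F11 | step 14 | C1 triethylsilyl ether of 21 | C=C([C@H](C[C@H]1OC1(C)C)OC(=O)/C(C)=C\C)[C@H]1C[C@@H]2O[C@]2(C)[C@@H](OC(=O)/C(C)=C\C)[C@@H]1O[Si](CC)(CC)CC
F0 | step 9 | none | none
A1 | alternative 1 | target lacking the ring epoxide (ring-closing metathesis product) | C=C([C@H](C[C@H]1OC1(C)C)OC(=O)/C(C)=C\C)[C@H]1CC=C(C)[C@@H](OC(=O)/C(C)=C\C)[C@@H]1O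
A2 | alternative 1 | acyclic triene with C5 vinyl and C2 isopropenyl groups (metathesis substrate) | C=C([C@H](C[C@H]1OC1(C)C)OC(=O)/C(C)=C\C)[C@@H](CC=C)[C@@H](O)[C@H](OC(=O)/C(C)=C\C)C(C)=C
A3 | alternative 2 | 5-hydroxy-4-hydroxy-4-methyl-2,3-bis(4-methoxybenzyloxy)cyclohexanone (Ferrier product) | O=C1C[C@H](O)[C@](C)(O)[C@@H](OCc2ccc(OC)cc2)[C@@H]1OCc1ccc(OC)cc1
A4 | alternative 2 | methyl 6-deoxy-3,4-bis-O-(4-methoxybenzyl)-2-C-methyl-α-D-hex-5-enopyranoside, gluco-configured at C2–C4 | C=C1O[C@H](OC)[C@](C)(O)[C@@H](OCc2ccc(OC)cc2)[C@@H]1OCc1ccc(OC)cc1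
A5 | alternative 3 | trans-6-(benzoyloxy)-4-methylcyclohex-3-enecarbonyl oxazolidinone | O=C(N1CCOC1=O)[C@H]1CC=C(C)C[C@@H]1OC(=O)c1ccccc1
A6 | alternative 3 | (E)-3-(benzoyloxy)acryloyl oxazolidinone | O=C(/C=C/OC(=O)c1ccccc1)N1CCOC1=O
A7 | alternative 3 | isoprene | C=CC(C)=C
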